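## Retrosynthetic overview

1. C1–C8, the last bond: acid-mediated cation–olefin closure of ring B in a dearomatised acylphloroglucinol whose quaternary C5 carries a prenyl group and a C15 "homolavandulyl" chain. The same acid unmasks the catechol.
2. C5–C6, the key bond: alkylative dearomatisation of the flat, symmetric 3,5-diprenyl benzophenone with a chiral C15 triflate. Aromaticity and symmetry are lost together and all 38 carbons are in place.
3. C15 triflate: from (R)-lavandulol, whose isopropenyl methyl group is lengthened by one prenyl unit. C7 comes from the chiral pool.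
4. Diprenyl benzophenone: phloroglucinol plus 3,4-dihydroxybenzonitrile (Houben–Hoesch), catechol masked as a cyclic orthoformate, then double C-prenylation.
5. Ring order: the aroyl ring and ring A (C1–C5 and C9, the former phloroglucinol ring) are bought as arenes. Ring B (C1, C5–C9) is the only ring made and it closes last.

Assumption: enantiopure (R)-(−)-lavandulol, the natural enantiomer, is bought; C1–C9 are the bicyclo[3.3.1]nonane positions of the target.

Stereocontrol in brief:
- C7 comes from lavandulol and is never touched.
- C5 is formed in step 6 without facial control. Dienone 14 and its C5 epimer form in about equal amounts, are carried on together, and the unwanted series is removed by HPLC after step 7.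
- C1 is fixed by the tether in step 7.
- C8 is set in step 7 by allylic strain in the cation. This is a conformational prediction, not a demonstrated result.

## Route

Step 1
Reactants: 1 phloroglucinol; 2 3,4-dihydroxybenzonitrile
Product: 4 maclurin, via ketiminium chloride 3 (not isolated)
Conditions: HCl (gas), ZnCl2, Et2O, 0 → 20 °C; then H2O, 100 °C
Reagents that add atoms: water, O
Why: Houben–Hoesch acylation, in which the nitrile activated by HCl and ZnCl2 attacks the very electron-rich ring of 1 once (the iminium product is deactivated) and the ketiminium salt is hydrolysed to the diaryl ketone; no stereocentre is formed.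

Step 2
Reactants: 4 maclurin
Product: 5 catechol orthoformate of maclurin
Conditions: HC(OEt)3 (3 equiv), Amberlyst 15 (cat.), toluene, 110 °C, Dean–Stark
Reagents that add atoms: triethyl orthoformate, CCOC(OCC)OCC
Why: Acid-catalysed transorthoesterification, in which only the catechol 1,2-diol can close the five-membered 2-ethoxy-1,3-benzodioxole while the 1,3-related phloroglucinol hydroxyls give at most open orthoesters that revert on work-up; the orthoester carbon is a new, uncontrolled and irrelevant stereocentre that is lost in step 7.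

Step 3
Reactants: 5 catechol orthoformate of maclurin; 6 prenyl bromide (2.2 equiv)
Product: 8 diprenyl ketone, via monoprenyl ketone 7 (not isolated)
Conditions: aq. KOH (10%), 0 °C, 2 h; NaH2PO4/Na2HPO4 buffer (pH 7) work-up
Reagents that add atoms: none
Why: Base-mediated C-prenylation of the phloroglucinolate in water, where hydrogen bonding at oxygen steers the allylic bromide to the two free ring carbons, and the orthoester is stable to alkali and to the neutral work-up; the product has two equivalent prenyl-bearing carbons and no new stereocentre.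

Step 4
Reactants: 9 (R)-lavandulol; 6 prenyl bromide
Product: 11 homolavandulol, via dilithio lavandulol 10 (not isolated)
Conditions: n-BuLi (2.2 equiv), TMEDA, Et2O, 0 → 20 °C; then 6, −78 → 0 °C; H2O
Reagents that add atoms: none
Why: Alkoxide-directed allylic lithiation (known for isoprenol and isopulegol) takes a proton from the isopropenyl methyl group to give a 2-substituted allyllithium with two equivalent CH2 ends, and SN2 alkylation by prenyl bromide turns that methyl into the homoprenyl arm; the stereocentre sits on the central allyl carbon, is not deprotonated and stays R.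

Step 5
Reactants: 11 homolavandulol
Product: 12 homolavandulyl triflate
Conditions: Tf2O, 2,6-lutidine, CH2Cl2, −78 °C; used at once
Reagents that add atoms: trifluoromethanesulfonic anhydride, O=S(=O)(OS(=O)(=O)C(F)(F)F)C(F)(F)F
Why: O-sulfonylation of the primary alcohol with a hindered base at low temperature gives a leaving group reactive enough for SN2 at the β-branched carbon; no bond at the stereocentre is touched.

Step 6
Reactants: 8 diprenyl ketone; 12 homolavandulyl triflate (1.3 equiv)
Product: 14 dearomatised dienone (6S epimer), via trilithium trienolate 13 (not isolated)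
Conditions: LiN(SiMe3)2 (3.1 equiv), THF, −78 °C; 12, −78 → 0 °C; AcOH quench
Reagents that add atoms: none
Why: Alkylative dearomatisation (SN2 C-alkylation of a lithium acylphloroglucinolate, lithium chelation favouring carbon over oxygen) through one of the two equivalent prenyl-bearing carbons destroys aromaticity and symmetry and creates the quaternary C5; the remote stereocentre of 12 gives no useful facial bias, so 14 forms with about an equal amount of its (6R) epimer (same constitution, opposite configuration at the new quaternary carbon), and the unseparated pair is taken into step 7.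

Step 7
Reactants: 14 dearomatised dienone (as the roughly 1:1 mixture with its C5 epimer from step 6)
Product: 17 target, via uncyclised catechol formate 15 (not isolated), via cyclised catechol formate 16 (not isolated)
Conditions: HCO2H (98%, 2% H2O), 0.01 M, 20 °C, monitored; evaporate; MeOH, NaHCO3, 0 °C, 15 min; HPLC
Reagents that add atoms: none
Why: Cation–olefin cyclisation by protic acid (intramolecular Markovnikov hydroalkylation), in which formic acid protonates the 1,1-disubstituted alkene and the tertiary C8 cation is captured by the prenylated enol carbon C1 on the only face the tether allows (so C1 follows C5) through a boat-shaped ring B with C7–H over C9, the homoprenyl arm eclipsing C7–H to minimise allylic strain so that the new methyl lands cis to the C7 prenyl group (8R), while the acid cleaves the orthoester and methanol the resulting formate; the C5 epimer of 14 cyclises to the (1R,5R,7S,8R) 7-exo diastereomer of the target, which has a differently shaped ring B and is removed by HPLC.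

## Compound list

1 | phloroglucinol (benzene-1,3,5-triol) | Oc1cc(O)cc(O)c1 | starting material
2 | 3,4-dihydroxybenzonitrile | N#Cc1ccc(O)c(O)c1 | starting material
3 | (3,4-dihydroxyphenyl)(2,4,6-trihydroxyphenyl)methaniminium chloride | [NH2+]=C(c1ccc(O)c(O)c1)c1c(O)cc(O)cc1O.[Cl-] | intermediate
4 | maclurin, (3,4-dihydroxyphenyl)(2,4,6-trihydroxyphenyl)methanone | O=C(c1ccc(O)c(O)c1)c1c(O)cc(O)cc1O | intermediate
5 | (2-ethoxy-1,3-benzodioxol-5-yl)(2,4,6-trihydroxyphenyl)methanone; orthoester carbon in both configurations here and in 7, 8, 13, 14 | O=C(c1ccc2OC(OCC)Oc2c1)c1c(O)cc(O)cc1O | intermediate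
6 | prenyl bromide (1-bromo-3-methylbut-2-ene) | CC(C)=CCBr | starting material
7 | (2-ethoxy-1,3-benzodioxol-5-yl)[2,4,6-trihydroxy-3-(3-methylbut-2-en-1-yl)phenyl]methanone | O=C(c1ccc2OC(OCC)Oc2c1)c1c(O)cc(O)c(CC=C(C)C)c1O | intermediate
8 | (2-ethoxy-1,3-benzodioxol-5-yl)[2,4,6-trihydroxy-3,5-bis(3-methylbut-2-en-1-yl)phenyl]methanone | O=C(c1ccc2OC(OCC)Oc2c1)c1c(O)c(CC=C(C)C)c(O)c(CC=C(C)C)c1O | intermediate
9 | (R)-lavandulol, (2R)-5-methyl-2-(prop-1-en-2-yl)hex-4-en-1-ol | OC[C@H](CC=C(C)C)C(C)=C | starting material
10 | lithium (2R)-2-(3-lithioprop-1-en-2-yl)-5-methylhex-4-en-1-olate | [Li]OC[C@H](CC=C(C)C)C(=C)C[Li] | intermediate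
11 | homolavandulol, (2R)-5-methyl-2-(6-methylhepta-1,5-dien-2-yl)hex-4-en-1-ol | OC[C@H](CC=C(C)C)C(=C)CCC=C(C)C | intermediate
12 | (2R)-5-methyl-2-(6-methylhepta-1,5-dien-2-yl)hex-4-en-1-yl trifluoromethanesulfonate | O=S(=O)(OC[C@H](CC=C(C)C)C(=C)CCC=C(C)C)C(F)(F)F | intermediate
13 | trilithium salt (2,4,6-tris-O-lithio) of 8 | [Li]Oc1c(CC=C(C)C)c(O[Li])c(CC=C(C)C)c(O[Li])c1C(=O)c1ccc2OC(OCC)Oc2c1 | intermediate
14 | (6S)-4-(2-ethoxy-1,3-benzodioxole-5-carbonyl)-3,5-dihydroxy-2,6-bis(3-methylbut-2-en-1-yl)-6-[(2S)-5-methyl-2-(6-methylhepta-1,5-dien-2-yl)hex-4-en-1-yl]cyclohexa-2,4-dien-1-one (one tautomer drawn) | CC(C)=CCCC(=C)[C@@H](CC=C(C)C)C[C@]1(CC=C(C)C)C(=O)C(CC=C(C)C)=C(O)C(C(=O)c2ccc3OC(OCC)Oc3c2)=C1O | intermediate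
15 | analogue of 14 in which the aroyl group is 3-(formyloxy)-4-hydroxybenzoyl (the 4-O-formate behaves alike) | CC(C)=CCCC(=C)[C@@H](CC=C(C)C)C[C@]1(CC=C(C)C)C(=O)C(CC=C(C)C)=C(O)C(C(=O)c2ccc(O)c(OC=O)c2)=C1O | intermediate
16 | (1S,5S,7S,8R)-3-[3-(formyloxy)-4-hydroxybenzoyl]-4-hydroxy-8-methyl-1,5,7-tris(3-methylbut-2-en-1-yl)-8-(4-methylpent-3-en-1-yl)bicyclo[3.3.1]non-3-ene-2,9-dione | CC(C)=CCC[C@]1(C)[C@@H](CC=C(C)C)C[C@]2(CC=C(C)C)C(=O)[C@@]1(CC=C(C)C)C(=O)C(C(=O)c1ccc(O)c(OC=O)c1)=C2O | intermediate
17 | (1S,5S,7S,8R)-3-(3,4-dihydroxybenzoyl)-4-hydroxy-8-methyl-1,5,7-tris(3-methylbut-2-en-1-yl)-8-(4-methylpent-3-en-1-yl)bicyclo[3.3.1]non-3-ene-2,9-dione | CC(C)=CCC[C@]1(C)[C@@H](CC=C(C)C)C[C@]2(CC=C(C)C)C(=O)[C@@]1(CC=C(C)C)C(=O)C(C(=O)c1ccc(O)c(O)c1)=C2O | target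

## Step count and risks

Total steps: 7. Longest linear sequence: 5 (steps 1, 2, 3, 6, 7 from phloroglucinol); the side branch (steps 4, 5) joins at step 6.

The three steps most likely to fail are 6, 7 and 4.

Step 6. The enolate may alkylate on oxygen, the homoallylic triflate may ionise before it is attacked, and there is no facial control, so at best half of the material is the useful epimer. The fallback sets out from 5 and returns at 14; it reverses the order of the alkylations so that the hindered SN2 happens on an unsubstituted aromatic carbon. The trianion of 5 (LiN(SiMe3)2, THF) is alkylated with 12 at one of its two free ring carbons to give the aromatic terpenyl ketone F1. Prenyl bromide 6 in aqueous KOH then fills the last free ring carbon to give the aromatic terpenyl prenyl ketone F2. A second, dearomatising prenylation (LiN(SiMe3)2, THF, 6) at the carbon that carries the terpenyl chain gives 14, again together with its C5 epimer, and this pair is handled as in step 7. The price is the geminal diprenyl regioisomer F3, formed by prenylation at the other carbon, which is separated.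

Step 7. The prenyl alkenes can be protonated too and closed onto enol oxygens as chroman-type ethers. The C8 cation can lose H7, which would scramble C7. Closure has to pass a boat-shaped ring B, and the C8 outcome rests on a conformational argument. The fallback sets out from 14 and returns at 17; it masks the chelated enol before cyclisation. Dienone 14 (still mixed with its C5 epimer, which behaves alike) is mono-O-methylated with TMSCHN2 (toluene–MeOH) to the vinylogous methyl ester F4 (one O-methyl regioisomer is drawn). F4 lacks the acidic triketone proton and one nucleophilic oxygen, and tolerates a longer or stronger acid treatment. Formic acid cyclisation and methanolysis as in step 7 give the cyclised methyl ether F5, separated from its 7-exo isomer. LiCl in DMSO at 120 °C then cleaves the methyl ether by SN2 at methyl to give 17.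

Step 4. Lithiation may occur at another allylic site or at the stereocentre, and the allyllithium may attack prenyl bromide in the SN2′ sense. The fallback sets out from 6 and returns at 11; it builds the stereocentre with an auxiliary instead of taking it from lavandulol. Commercial 3-methylbut-3-en-1-ol is lithiated in the same way (n-BuLi, TMEDA) and alkylated with 6 to 7-methyl-3-methylideneoct-6-en-1-ol F6. Oxidation (Dess–Martin periodinane, then NaClO2) gives the acid F7. Its mixed pivalic anhydride acylates lithiated (R)-4-benzyl-1,3-oxazolidin-2-one to the imide F8. NaN(SiMe3)2 and 6 give the α-prenylated imide F9 (Evans alkylation: α-attack of the dienolate, anti to the benzyl group). LiBH4 reduction releases 11.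

## Further compounds

F1 | step 6 | (2-ethoxy-1,3-benzodioxol-5-yl){2,4,6-trihydroxy-3-[(2S)-5-methyl-2-(6-methylhepta-1,5-dien-2-yl)hex-4-en-1-yl]phenyl}methanone | O=C(c1ccc2OC(OCC)Oc2c1)c1c(O)cc(O)c(C[C@H](CC=C(C)C)C(=C)CCC=C(C)C)c1O
F2 | step 6 | 5-(3-methylbut-2-en-1-yl) derivative of F1 (aromatic; terpenyl and prenyl groups on the two ring carbons) | O=C(c1ccc2OC(OCC)Oc2c1)c1c(O)c(CC=C(C)C)c(O)c(C[C@H](CC=C(C)C)C(=C)CCC=C(C)C)c1O
F3 | step 6 | geminal diprenyl regioisomer of 14: 4-(2-ethoxy-1,3-benzodioxole-5-carbonyl)-3,5-dihydroxy-6,6-bis(3-methylbut-2-en-1-yl)-2-[(2S)-5-methyl-2-(6-methylhepta-1,5-dien-2-yl)hex-4-en-1-yl]cyclohexa-2,4-dien-1-one | CC(C)=CCC1(CC=C(C)C)C(=O)C(C[C@H](CC=C(C)C)C(=C)CCC=C(C)C)=C(O)C(C(=O)c2ccc3OC(OCC)Oc3c2)=C1O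
F4 | step 7 | 5-O-methyl ether (vinylogous methyl ester) of 14 | CC(C)=CCCC(=C)[C@@H](CC=C(C)C)C[C@]1(CC=C(C)C)C(=O)C(CC=C(C)C)=C(O)C(C(=O)c2ccc3OC(OCC)Oc3c2)=C1OC
F5 | step 7 | 4-O-methyl enol ether of 17 | CC(C)=CCC[C@]1(C)[C@@H](CC=C(C)C)C[C@]2(CC=C(C)C)C(=O)[C@@]1(CC=C(C)C)C(=O)C(C(=O)c1ccc(O)c(O)c1)=C2OC
F6 | step 4 | 7-methyl-3-methylideneoct-6-en-1-ol | OCCC(=C)CCC=C(C)C
F7 | step 4 | 7-methyl-3-methylideneoct-6-enoic acid | OC(=O)CC(=C)CCC=C(C)C
F8 | step 4 | (4R)-4-benzyl-3-(7-methyl-3-methylideneoct-6-enoyl)-1,3-oxazolidin-2-one | O=C1OC[C@@H](Cc2ccccc2)N1C(=O)CC(=C)CCC=C(C)C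
F9 | step 4 | (4R)-4-benzyl-3-[(2R)-5-methyl-2-(6-methylhepta-1,5-dien-2-yl)hex-4-enoyl]-1,3-oxazolidin-2-one | O=C1OC[C@@H](Cc2ccccc2)N1C(=O)[C@H](CC=C(C)C)C(=C)CCC=C(C)C
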